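(The numbers of this flask are made up; the flask was simulated.)

Each turnover takes one J and one Q and gives one L, so with Q the smaller charge, L stops at the ratio of the charges.

| setting | elm | alder | oak |
|---|---|---|---|
| J | 0.062 M | 0.062 M | 0.062 M (fed, over 20 min) |
| Q | 0.0434 M | 0.0434 M (fed, over 20 min) | 0.0434 M |
| Z | 3.1 mM | 3.1 mM | 3.1 mM |
| time | 30 min | 30 min | 30 min |
| remark | everything together at the start | all else is in the flask from the start; the feed brings no volume worth counting | all else is in the flask from the start; the feed brings no volume worth counting |

    Q + Z → Q.Z (k1 = 15 L mol⁻¹ s⁻¹)
    E → Z + L (k2 = 1.6 s⁻¹)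
    Q.Z → X (k3 = 1.2 s⁻¹)
    J.X → E (k4 = 0.060 s⁻¹)
    J + X ⇌ J.X (K5 = 3.0 L mol⁻¹, k5 = 18 L mol⁻¹ s⁻¹)

- the best flask by amount of L, in percent of the J charged; "all alike" if 1.5 percentage points covers them all (elm / alder / oak / all alike)
- amount of L at the end, in percent of the J charged, elm
- amount of L at the end, in percent of the J charged, alder
- amount of L at the end, in percent of the J charged, oak

**The charges.** Q is the limiting reagent, being charged at less than J, so I put the ceiling on L at 70.0% of the J charged.

**The clock.** My second way uses rates. At elm's starting charges, X goes forward through J more slowly than Z takes up Q, or than Q.Z and E pass on. So I take X as the resting state. J.X falls back faster than it goes on to E, so it stands in equilibrium with X, and J decays pseudo-first-order. Taking the whole catalyst as X, I call its constant the J clock, the product 0.060 s⁻¹ × 3.0 L mol⁻¹ × 3.1 mM, which is 0.0335 min⁻¹: on this reckoning, the logarithm of [J] at the start over [J] now grows by that much each minute. In elm it reads 1.00 at 30 min, which gives L of 63.4%. The ceiling needs a reading of 1.20, more than elm gets. The two ways part, and the ceiling is the one that cheats at this time, so I commit to the clock. In oak, J arrives on average halfway through the feed, so I reckon the clock at 0.670 and L at 48.8%, less than my figure for elm. Alder I do not reckon.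

**The forecast.** It gives elm 60.2%, alder 56.3% and oak 45.5%, and names elm best; of the mechanism it says “The slow step is J.X → E, with X and J.X in fast equilibrium”. Its elm figure is below mine.

**The result.** The simulation gives elm 57.1%, alder 53.7% and oak 43.1%, with elm best, and the forecast held on each. J left in elm reads 0.855 on the clock, against my 1.00; X there is 86.5% of the catalyst at 15.0 min, not the whole of it as I took. Elm reaches the ceiling later, 70.0% at 300 min. Oak trails elm by 14 percentage points, and the backward run of J.X to J + X is the largest single effect on that gap: without it the gap is 0 points.

**Less Q.** Take a flask like oak with 0.011 M of Q. Its ceiling is 17.7%, which needs a clock reading of 0.195, less than oak's 0.670, so I expect it to reach the ceiling. It gives 17.7% at 30.0 min, with Q at 0%.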